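Target in the east flask stood at 44.7% of the substrate charged after 10.0 min, barely above the 44.3% read at 8.00 min, while its coupling partner was charged at 70.0% of the substrate.

in all of them: substrate 1.4 M; free catalyst 4.6 mM
- east: coupling partner 0.98 M; temperature 60 °C; the very flask that is asked about, followed so far
- north-west: coupling partner 0.98 M; temperature 45 °C; run made earlier
- flask: coupling partner 0.980 M; temperature 60 °C; time 12 min

- east (time / min: target / %): 1.50: 16.4; 3.00: 28.0; 5.00: 36.5; 6.00: 39.8; 8.00: 44.3; 10.0: 44.7
- north-west (time / min: target / %): 3.00: 12.3; 6.00: 21.6; 10.0: 31.0; 12.0: 33.0; 15.0: 38.0; 20.0: 41.4

(each reading ± 1 percentage point)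

- Tuesday's: at 12 min take out 90% of the target then present, then wait 25 min
- Thursday's: at 12 min raise the temperature by 15 K, then wait 25 min
- Sunday's: at 12 min add free catalyst, 100% of the amount charged, then wait 25 min
- Wednesday's: at 12 min add coupling partner, 50.0% of the amount charged, then wait 25 min
- Friday's: change nothing and wait 25 min more

- target taken out counts as made
- additions bring no volume worth counting

1. target, in percent of the substrate first charged, at 12 min
2. the option that brings most further target ("none" if no option brings more than 2 percentage points) (Tuesday's / Thursday's / Sunday's / Wednesday's / Friday's / none)
3. target present, with what was taken out counted in, in percent of the substrate first charged, after Tuesday's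
4. target present, with what was taken out counted in, in percent of the substrate first charged, after Thursday's

Two of us read these runs differently. The one who made the forecast sees “a fixed yield per catalyst charge”, about 143 turnovers. That view gives 45.5% at the asked time, 46.7% after Tuesday's, 46.8% after Thursday's, and Sunday's as the best option.

I read the same flat top another way. The north-west run at 45 °C had reached 41.4% by 20.0 min and was still climbing, and a used-up reagent is another way to get a flat top. So I take the coupling partner as the limiting reagent, with some side path using part of what it could give. My number is the target at the flat top divided by the partner's share of the substrate, 0.639, the yield on partner. Wednesday's adds 50.0% of the partner charge, which is 35.0% of the substrate, so I expect 22 percentage points more target. On this view Sunday's brings less than 2 points. I expect no more from Tuesday's and Thursday's than the forecast does.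

The simulation gives 45.1% at the asked time and Wednesday's as the best option, with 20 points further target, against the 22 points that my yield on partner gave. Sunday's brings 0.18 points. Tuesday's ends at 56.2% and Thursday's at 55.2%, higher than the forecast's figures  and higher than I expected. The forecast's flat line holds for the flask left alone: Friday's brings 0.19 points, and at 120 min target still stands at 45.2%.

    target ⇌ isomer of the product (K = 0.360, k = 0.00170 s⁻¹, Ea = 92.0 kJ mol⁻¹, ΔH = −73.0 kJ mol⁻¹)
    catalyst intermediate C → free catalyst + target (k = 3.30 s⁻¹, Ea = 64.0 kJ mol⁻¹)
    coupling partner + free catalyst ⇌ catalyst intermediate A (K = 0.200 M⁻¹, k = 4.30 M⁻¹ s⁻¹, Ea = 66.0 kJ mol⁻¹, ΔH = −21.0 kJ mol⁻¹)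
    coupling partner + free catalyst + target → free catalyst + over-reaction product (k = 0.190 M⁻² s⁻¹, Ea = 48.0 kJ mol⁻¹)
    catalyst intermediate A → catalyst intermediate B (k = 7.30 s⁻¹, Ea = 81.0 kJ mol⁻¹)
    substrate + catalyst intermediate B → catalyst intermediate C (k = 28.0 M⁻¹ s⁻¹, Ea = 52.0 kJ mol⁻¹)
    (constants at 60 °C)

In the east flask at 12 min the coupling partner is down to 3.28% of its charge and free catalyst stands at 98.2% of the catalyst charged, with target at 45.1% and isomer of the product at 14.6% of the substrate. Target and isomer relax by their step alone with a half-life of 1.80 min, so 6.67 half-lives fit into the asked time. The neighbour flask is charged with 0.24 M of coupling partner, which is 17.1% of the substrate, the yield on partner turns that charge into 10.9%, and that neighbour holds 12.1% target at the asked time.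

(The numbers in the tables were computed with constants of no real substance, and the scatter is random.)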